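**Plan**

- The target is 18-acetoxylabda-8(17),13E-dien-15-oic acid (5α-H, 9α-H, 10β-CH3, 4α-CH2OAc equatorial, 4β-CH3 axial). The retrosynthesis cuts C12–C13 (sp3–sp2 coupling), C8=C17 and C11=C12 (two methylenations), and finally C5–C10 together with C8–C9.
- Enabling feature: ring B (C5–C10) has a trans C5/C10 fusion, the C10 methyl cis to the C9 chain and an sp2 C8 that can start as C–O. C5–C8 is therefore a 1-silyloxy diene and C9=C10 an (E)-3-methyl enal, linked through C1–C4 (ring A).
- Forward: the malonate carbon becomes C4 and receives the pentynyl arm (C3–C1, C10, C9) and the butenyl arm (C5–C8). The esters become the spiro-acetonide, and the alkyne becomes the (E)-enal. Rings A and B close together in step 9. The chain is then joined at C11/C12, C8 becomes C=CH2, and the two C4 arms are told apart last.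
- Stereochemistry: the absolute configuration comes from a chiral oxazaborolidinium catalyst. C5/C9/C10 follow from the endo transition state and the (E) alkenes. 13E comes from an (E)-enol triflate. C4 comes from faster acylation of the equatorial CH2OH, the axial arm being screened by the C10 methyl.

Key step: step 9

Numbering: bicyclic compounds carry labdane numbers (C18 = 4α arm, C19 = 4β arm, C20 = C10 methyl); β is the face of the C10 methyl.

Assumption: the sense of induction is taken from the formyl C–H···O pre-transition-state picture of oxazaborolidinium–enal complexes, which points to the (R)-configured catalyst for addition to the C9-Si/C10-Re face; if the opposite sense is found, the (S)-antipode is used unchanged.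

**Route**

Step 1
Reactants: 1 diethyl malonate; 2 5-chloropent-1-yne
Product: 3 diethyl 2-(pent-4-yn-1-yl)propanedioate
Conditions: NaH, excess 1, NaI (cat.), THF/DMF, 0 → 70 °C
Reagents that add atoms: none
Why: Malonic ester alkylation (SN2 with in situ Finkelstein activation of the primary chloride); excess malonate suppresses dialkylation and the far less acidic alkyne C–H is untouched.

Step 2
Reactants: 3 diethyl 2-(pent-4-yn-1-yl)propanedioate; 4 2-vinyloxirane (racemic)
Product: 5 diethyl 2-[(2E)-4-hydroxybut-2-en-1-yl]-2-(pent-4-yn-1-yl)propanedioate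
Conditions: Pd(PPh3)4 (3 mol %), THF, 0 °C → rt
Reagents that add atoms: none
Why: Tsuji–Trost allylic alkylation under neutral conditions, in which zerovalent palladium opens the vinyl epoxide to a π-allyl alkoxide that deprotonates the malonate and is attacked at the distal terminus (1,4-addition); the alkene geometry is of no consequence because it is reset in steps 6 and 7.

Step 3
Reactants: 5 diethyl 2-[(2E)-4-hydroxybut-2-en-1-yl]-2-(pent-4-yn-1-yl)propanedioate
Product: 6 2-[(2E)-4-hydroxybut-2-en-1-yl]-2-(pent-4-yn-1-yl)propane-1,3-diol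
Conditions: LiAlH4, THF, 0 °C → rt; aqueous NaOH work-up
Reagents that add atoms: none
Why: Hydride reduction of both esters to the 2,2-disubstituted propane-1,3-diol; the isolated alkyne and alkene are inert to LiAlH4 at this temperature.

Step 4
Reactants: 6 2-[(2E)-4-hydroxybut-2-en-1-yl]-2-(pent-4-yn-1-yl)propane-1,3-diol
Product: 7 (2E)-4-[2,2-dimethyl-5-(pent-4-yn-1-yl)-1,3-dioxan-5-yl]but-2-en-1-ol
Conditions: Me2C(OMe)2, PPTS (cat.), acetone, rt; then MeOH, rt
Reagents that add atoms: 2,2-dimethoxypropane, COC(C)(C)OC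
Why: Acid-catalysed transketalisation gives the six-membered 1,3-dioxane at the 1,3-diol only, and any acyclic mixed ketal on the allylic hydroxyl is removed by the brief methanolysis.

Step 5
Reactants: 7 (2E)-4-[2,2-dimethyl-5-(pent-4-yn-1-yl)-1,3-dioxan-5-yl]but-2-en-1-ol
Product: 9 (2E)-4-{5-[(4E)-5-iodo-4-methylpent-4-en-1-yl]-2,2-dimethyl-1,3-dioxan-5-yl}but-2-en-1-ol, via alkenyl(dimethyl)alane 8 (not isolated)
Conditions: Me3Al (4 equiv), Cp2ZrCl2 (20 mol %), H2O (1 equiv), CH2Cl2, −20 °C; then iodine, THF, −20 → 0 °C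
Reagents that add atoms: trimethylaluminium, C[Al](C)C; iodine, [I][I]
Why: Negishi zirconium-catalysed carboalumination adds methyl and aluminium syn across the terminal alkyne (aluminium on the terminal carbon) and iodinolysis with retention gives the (E)-iodoalkene; the hydroxyl is masked in situ as its aluminium alkoxide and the fast, cold, water-accelerated protocol is chosen to spare the acetonide.

Step 6
Reactants: 9 (2E)-4-{5-[(4E)-5-iodo-4-methylpent-4-en-1-yl]-2,2-dimethyl-1,3-dioxan-5-yl}but-2-en-1-ol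
Product: 10 (2E)-4-{5-[(4E)-5-iodo-4-methylpent-4-en-1-yl]-2,2-dimethyl-1,3-dioxan-5-yl}but-2-enal
Conditions: MnO2 (activated, excess), CH2Cl2, rt
Reagents that add atoms: none
Why: Chemoselective heterogeneous MnO2 oxidation of the allylic alcohol to the (E)-enal under neutral conditions that leave the iodoalkene and acetonide alone.

Step 7
Reactants: 10 (2E)-4-{5-[(4E)-5-iodo-4-methylpent-4-en-1-yl]-2,2-dimethyl-1,3-dioxan-5-yl}but-2-enal
Product: 11 tert-butyl{[(1E,3E)-4-{5-[(4E)-5-iodo-4-methylpent-4-en-1-yl]-2,2-dimethyl-1,3-dioxan-5-yl}buta-1,3-dien-1-yl]oxy}dimethylsilane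
Conditions: TBSOTf, Et3N, Et2O, 0 °C → rt; chromatography on Et3N-deactivated silica
Reagents that add atoms: tert-butyldimethylsilyl triflate, CC(C)(C)[Si](C)(C)OS(=O)(=O)C(F)(F)F
Why: Silyl dienol ether formation by O-silylation and γ-deprotonation of the s-trans enal, which should give the (1E) enol ether while the quaternary C4 substituent enforces the (3E) geometry.

Step 8
Reactants: 11 tert-butyl{[(1E,3E)-4-{5-[(4E)-5-iodo-4-methylpent-4-en-1-yl]-2,2-dimethyl-1,3-dioxan-5-yl}buta-1,3-dien-1-yl]oxy}dimethylsilane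
Product: 14 (2E)-6-{5-[(1E,3E)-4-(tert-butyldimethylsilyloxy)buta-1,3-dien-1-yl]-2,2-dimethyl-1,3-dioxan-5-yl}-3-methylhex-2-enal, via alkenyllithium 12 (not isolated), via lithium hemiaminal alkoxide 13 (not isolated)
Conditions: t-BuLi (2.1 equiv), Et2O, −78 °C; DMF, −78 → 0 °C; pH 7 buffer
Reagents that add atoms: N,N-dimethylformamide, CN(C)C=O
Why: Iodine–lithium exchange with retention of alkene geometry followed by formylation with DMF (Bouveault aldehyde synthesis) delivers the (E)-3-methyl enal at −78 °C with a non-acidic work-up that the silyl dienol ether tolerates.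

Step 9
Reactants: 14 (2E)-6-{5-[(1E,3E)-4-(tert-butyldimethylsilyloxy)buta-1,3-dien-1-yl]-2,2-dimethyl-1,3-dioxan-5-yl}-3-methylhex-2-enal
Product: 15 8β-(tert-butyldimethylsilyloxy)-18,19-(isopropylidenedioxy)-12,13,14,15,16,17-hexanorlabd-6-en-11-al (5α-H, 9β-CHO, 10β-CH3, trans-fused)
Conditions: (R)-3,3-diphenyl-1-(2-methylphenyl)tetrahydro-1H,3H-pyrrolo[1,2-c][1,3,2]oxazaborole (20 mol %), HN(SO2CF3)2 (17 mol %), CH2Cl2, −78 → −40 °C; Et3N quench
Reagents that add atoms: none
Why: The protonated oxazaborolidine binds the formyl oxygen of 14 and lowers the LUMO of the (E)-enal, so that a concerted but asynchronous [4+2] cycloaddition takes place in which the nucleophilic diene terminus C5 bonds to the β-carbon C10 ahead of the bond from the silyloxy-bearing C8 to C9; the closest known reaction type is the chiral-oxazaborolidinium-catalysed enantioselective type 1 intramolecular Diels–Alder reaction of trienals to trans-fused bicycles. Ring B closes as the cyclohexene of the cycloaddition itself (bonds C5–C10 and C8–C9, new C6=C7), and ring A closes through the same C5–C10 bond as the six-membered ring spanned by the C1–C4 tether in a chair-like, fused (not bridged) mode. C9 and C10 come out cis (9β-CHO, 10β-CH3) because the addition is suprafacial on the (E)-enal, C5 comes out trans to the C10 methyl (5α-H) because the formyl group sits endo under the diene while the tether adopts the chair, and C8 carries its silyloxy group β because the (1E)-dienol ether places it on the face of the endo formyl group; the absolute sense is set by the catalyst, whose aryl group blocks one enal face so that the diene adds to the C9-Si/C10-Re face. The step needs endo (trans-fusion) and enantiofacial selectivity and a useful rate for a β,β-disubstituted enal: the single Lewis-basic formyl group gives one defined catalyst complex, the electron-rich silyloxy diene is polarity-matched with the enal, and the spiro-acetonide at C4 accelerates closure (Thorpe–Ingold effect) while keeping C4 non-stereogenic. A C8 epimer arising from any (1Z)-dienol ether would be harmless, since C8 becomes sp2 in step 15.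

Step 10
Reactants: 15 8β-(tert-butyldimethylsilyloxy)-18,19-(isopropylidenedioxy)-12,13,14,15,16,17-hexanorlabd-6-en-11-al
Product: 16 8β-(tert-butyldimethylsilyloxy)-18,19-(isopropylidenedioxy)-12,13,14,15,16,17-hexanorlabdan-11-al
Conditions: H2 (1 atm), Pd on carbon (10 %), EtOAc, rt; crude 15 used without storage
Reagents that add atoms: none
Why: Heterogeneous catalytic hydrogenation saturates the cis-disubstituted C6=C7 alkene without creating a stereocentre, and the aldehyde and silyl ether are inert under these conditions.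

Step 11
Reactants: 16 8β-(tert-butyldimethylsilyloxy)-18,19-(isopropylidenedioxy)-12,13,14,15,16,17-hexanorlabdan-11-al
Product: 17 8β-(tert-butyldimethylsilyloxy)-18,19-(isopropylidenedioxy)-13,14,15,16,17-pentanorlabd-11-ene
Conditions: Ph3PCH3Br, KN(SiMe3)2, THF, −78 → 0 °C
Reagents that add atoms: methyltriphenylphosphonium bromide, C[P+](c1ccccc1)(c1ccccc1)c1ccccc1.[Br-]
Why: Wittig methylenation with the salt-free ylide at low temperature, where addition to the formyl group should outrun enolisation, leaving the equatorial C9 configuration and the 8-silyloxy group in place.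

Step 12
Reactants: 18 tert-butyl 3-oxobutanoate
Product: 19 tert-butyl (2E)-3-{[(trifluoromethyl)sulfonyl]oxy}but-2-enoate
Conditions: Tf2O, aq Me4NOH, hexane, 5–10 °C
Reagents that add atoms: trifluoromethanesulfonic anhydride, O=S(=O)(OS(=O)(=O)C(F)(F)F)C(F)(F)F
Why: O-Triflation of the β-keto ester enolate with a non-chelating tetraalkylammonium counter-ion proceeds through the open enolate and gives the (E)-enol triflate (triflate trans to the ester).

Step 13
Reactants: 17 8β-(tert-butyldimethylsilyloxy)-18,19-(isopropylidenedioxy)-13,14,15,16,17-pentanorlabd-11-ene; 19 tert-butyl (2E)-3-{[(trifluoromethyl)sulfonyl]oxy}but-2-enoate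
Product: 21 tert-butyl 8β-(tert-butyldimethylsilyloxy)-18,19-(isopropylidenedioxy)-17-norlabd-13E-en-15-oate, via B-alkyl-9-borabicyclo[3.3.1]nonane 20 (not isolated)
Conditions: 9-BBN-H, THF, 0 → 50 °C; then 19, PdCl2(dppf) (5 mol %; dppf = 1,1'-bis(diphenylphosphino)ferrocene), AsPh3, aq K3PO4, DMF, rt
Reagents that add atoms: none
Why: Anti-Markovnikov hydroboration of the only alkene by 9-BBN followed by B-alkyl Suzuki–Miyaura coupling (oxidative addition of zerovalent palladium to the enol triflate with retention) forms C12–C13 and fixes the 13E geometry.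

Step 14
Reactants: 21 tert-butyl 8β-(tert-butyldimethylsilyloxy)-18,19-(isopropylidenedioxy)-17-norlabd-13E-en-15-oate
Product: 22 tert-butyl 8β-hydroxy-18,19-(isopropylidenedioxy)-17-norlabd-13E-en-15-oate
Conditions: Bu4NF, THF, rt → 50 °C
Reagents that add atoms: none
Why: Fluoride-mediated desilylation of the hindered axial silyl ether; the tert-butyl ester and the acetonide are stable to fluoride.

Step 15
Reactants: 22 tert-butyl 8β-hydroxy-18,19-(isopropylidenedioxy)-17-norlabd-13E-en-15-oate
Product: 23 tert-butyl 18,19-(isopropylidenedioxy)-8-oxo-17-norlabd-13E-en-15-oate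
Conditions: Dess–Martin periodinane, pyridine, CH2Cl2, 0 °C → rt
Reagents that add atoms: none
Why: Dess–Martin oxidation of the secondary alcohol to the C8 ketone under buffered conditions; the C9 chain is already equatorial, so C9 is not at risk of epimerisation.

Step 16
Reactants: 23 tert-butyl 18,19-(isopropylidenedioxy)-8-oxo-17-norlabd-13E-en-15-oate
Product: 24 tert-butyl 18,19-(isopropylidenedioxy)labda-8(17),13E-dien-15-oate
Conditions: Zn, CH2Br2, TiCl4 (premixed in THF, 5 °C); then 23, CH2Cl2, 0 °C → rt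
Reagents that add atoms: dibromomethane, BrCBr
Why: Lombardo methylenation with the non-basic zinc/titanium methylene reagent converts the hindered, enolisable ketone into the exocyclic alkene chemoselectively beside the ester, without isomerising the 13E enoate.

Step 17
Reactants: 24 tert-butyl 18,19-(isopropylidenedioxy)labda-8(17),13E-dien-15-oate
Product: 25 tert-butyl 18,19-dihydroxylabda-8(17),13E-dien-15-oate
Conditions: AcOH/H2O/THF (3:1:1), 40 °C
Reagents that add atoms: none
Why: Mild aqueous-acid hydrolysis of the acetonide, under which the exocyclic alkene and the tert-butyl ester should persist.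

Step 18
Reactants: 25 tert-butyl 18,19-dihydroxylabda-8(17),13E-dien-15-oate
Product: 26 tert-butyl 18-acetoxy-19-hydroxylabda-8(17),13E-dien-15-oate
Conditions: AcCl (1.05 equiv), 2,4,6-collidine, CH2Cl2, −78 → −40 °C
Reagents that add atoms: acetyl chloride, CC(Cl)=O
Why: Kinetic, sterically controlled monoacylation in which the equatorial 4α-hydroxymethyl group should react faster than the axial one that is 1,3-diaxial to the C10 methyl, so that C4 becomes stereogenic with the acetate on C18.

Step 19
Reactants: 26 tert-butyl 18-acetoxy-19-hydroxylabda-8(17),13E-dien-15-oate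
Product: 27 tert-butyl 18-acetoxy-19-[(phenoxycarbonothioyl)oxy]labda-8(17),13E-dien-15-oate
Conditions: PhOC(S)Cl, pyridine, DMAP (cat.), CH2Cl2, 0 °C → rt
Reagents that add atoms: O-phenyl carbonochloridothioate, S=C(Cl)Oc1ccccc1
Why: Thioacylation of the remaining neopentyl alcohol (first stage of a Barton–McCombie deoxygenation) with a reactive chlorothionoformate at or below room temperature, chosen to avoid 1,3-acetyl migration.

Step 20
Reactants: 27 tert-butyl 18-acetoxy-19-[(phenoxycarbonothioyl)oxy]labda-8(17),13E-dien-15-oate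
Product: 28 tert-butyl 18-acetoxylabda-8(17),13E-dien-15-oate
Conditions: Bu3SnH, AIBN, toluene, 110 °C, slow addition
Reagents that add atoms: none
Why: Barton–McCombie radical deoxygenation, in which the stannyl radical adds to the thiocarbonyl group, β-scission releases the primary C19 radical (no β-hydrogen on C4, so no thermal elimination) and hydrogen transfer from the stannane gives the axial methyl without touching C4.

Step 21
Reactants: 28 tert-butyl 18-acetoxylabda-8(17),13E-dien-15-oate
Product: 30 18-acetoxylabda-8(17),13E-dien-15-oic acid, via trimethylsilyl ester 29 (not isolated)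
Conditions: TMSOTf, 2,6-lutidine, CH2Cl2, 0 °C; then H2O
Reagents that add atoms: none
Why: Silyl-triflate-mediated cleavage of the tert-butyl ester (loss of 2-methylpropene) gives the silyl ester, which hydrolyses on work-up; the buffered, non-protic conditions should spare the primary acetate and the exocyclic alkene.

**Compound list**

1 | diethyl malonate | CCOC(=O)CC(=O)OCC | starting material
2 | 5-chloropent-1-yne | C#CCCCCl | starting material
3 | diethyl 2-(pent-4-yn-1-yl)propanedioate | CCOC(=O)C(CCCC#C)C(=O)OCC | intermediate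
4 | 2-vinyloxirane (racemic) | C=CC1CO1 | starting material
5 | diethyl 2-[(2E)-4-hydroxybut-2-en-1-yl]-2-(pent-4-yn-1-yl)propanedioate | CCOC(=O)C(CCCC#C)(C/C=C/CO)C(=O)OCC | intermediate
6 | 2-[(2E)-4-hydroxybut-2-en-1-yl]-2-(pent-4-yn-1-yl)propane-1,3-diol | OCC(CO)(CCCC#C)C/C=C/CO | intermediate
7 | (2E)-4-[2,2-dimethyl-5-(pent-4-yn-1-yl)-1,3-dioxan-5-yl]but-2-en-1-ol | CC1(C)OCC(CCCC#C)(C/C=C/CO)CO1 | intermediate
8 | (E)-alkenyl(dimethyl)alane of 7 with the hydroxyl as its dimethylaluminium alkoxide | C[Al](C)/C=C(\C)CCCC1(C/C=C/CO[Al](C)C)COC(C)(C)OC1 | intermediate (not isolated)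
9 | (2E)-4-{5-[(4E)-5-iodo-4-methylpent-4-en-1-yl]-2,2-dimethyl-1,3-dioxan-5-yl}but-2-en-1-ol | I/C=C(\C)CCCC1(C/C=C/CO)COC(C)(C)OC1 | intermediate
10 | (2E)-4-{5-[(4E)-5-iodo-4-methylpent-4-en-1-yl]-2,2-dimethyl-1,3-dioxan-5-yl}but-2-enal | I/C=C(\C)CCCC1(C/C=C/C=O)COC(C)(C)OC1 | intermediate
11 | tert-butyl{[(1E,3E)-4-{5-[(4E)-5-iodo-4-methylpent-4-en-1-yl]-2,2-dimethyl-1,3-dioxan-5-yl}buta-1,3-dien-1-yl]oxy}dimethylsilane | I/C=C(\C)CCCC1(/C=C/C=C/O[Si](C)(C)C(C)(C)C)COC(C)(C)OC1 | intermediate
12 | (E)-alkenyllithium from 11 | [Li]/C=C(\C)CCCC1(/C=C/C=C/O[Si](C)(C)C(C)(C)C)COC(C)(C)OC1 | intermediate (not isolated)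
13 | lithium hemiaminal alkoxide (DMF adduct of 12) | CN(C)C(O[Li])/C=C(\C)CCCC1(/C=C/C=C/O[Si](C)(C)C(C)(C)C)COC(C)(C)OC1 | intermediate (not isolated)
14 | (2E)-6-{5-[(1E,3E)-4-(tert-butyldimethylsilyloxy)buta-1,3-dien-1-yl]-2,2-dimethyl-1,3-dioxan-5-yl}-3-methylhex-2-enal | O=C/C=C(\C)CCCC1(/C=C/C=C/O[Si](C)(C)C(C)(C)C)COC(C)(C)OC1 | intermediate (key-step precursor)
15 | 8β-(tert-butyldimethylsilyloxy)-18,19-(isopropylidenedioxy)-12,13,14,15,16,17-hexanorlabd-6-en-11-al (5α-H, 9α-H, 10β-CH3) | [C@H]1(O[Si](C)(C)C(C)(C)C)C=C[C@H]2C3(COC(C)(C)OC3)CCC[C@]2(C)[C@H]1C=O | intermediate (key-step product)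
16 | 8β-(tert-butyldimethylsilyloxy)-18,19-(isopropylidenedioxy)-12,13,14,15,16,17-hexanorlabdan-11-al | [C@H]1(O[Si](C)(C)C(C)(C)C)CC[C@H]2C3(COC(C)(C)OC3)CCC[C@]2(C)[C@H]1C=O | intermediate
17 | 8β-(tert-butyldimethylsilyloxy)-18,19-(isopropylidenedioxy)-13,14,15,16,17-pentanorlabd-11-ene | [C@H]1(O[Si](C)(C)C(C)(C)C)CC[C@H]2C3(COC(C)(C)OC3)CCC[C@]2(C)[C@H]1C=C | intermediate
18 | tert-butyl 3-oxobutanoate | CC(=O)CC(=O)OC(C)(C)C | starting material
19 | tert-butyl (2E)-3-{[(trifluoromethyl)sulfonyl]oxy}but-2-enoate | C/C(OS(=O)(=O)C(F)(F)F)=C\C(=O)OC(C)(C)C | intermediate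
20 | B-(C12-alkyl)-9-borabicyclo[3.3.1]nonane from 17 | [C@H]1(O[Si](C)(C)C(C)(C)C)CC[C@H]2C3(COC(C)(C)OC3)CCC[C@]2(C)[C@H]1CCB1C2CCCC1CCC2 | intermediate (not isolated)
21 | tert-butyl 8β-(tert-butyldimethylsilyloxy)-18,19-(isopropylidenedioxy)-17-norlabd-13E-en-15-oate | [C@H]1(O[Si](C)(C)C(C)(C)C)CC[C@H]2C3(COC(C)(C)OC3)CCC[C@]2(C)[C@H]1CC/C(C)=C/C(=O)OC(C)(C)C | intermediate
22 | tert-butyl 8β-hydroxy-18,19-(isopropylidenedioxy)-17-norlabd-13E-en-15-oate | [C@H]1(O)CC[C@H]2C3(COC(C)(C)OC3)CCC[C@]2(C)[C@H]1CC/C(C)=C/C(=O)OC(C)(C)C | intermediate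
23 | tert-butyl 18,19-(isopropylidenedioxy)-8-oxo-17-norlabd-13E-en-15-oate | O=C1CC[C@H]2C3(COC(C)(C)OC3)CCC[C@]2(C)[C@H]1CC/C(C)=C/C(=O)OC(C)(C)C | intermediate
24 | tert-butyl 18,19-(isopropylidenedioxy)labda-8(17),13E-dien-15-oate | C=C1CC[C@H]2C3(COC(C)(C)OC3)CCC[C@]2(C)[C@H]1CC/C(C)=C/C(=O)OC(C)(C)C | intermediate
25 | tert-butyl 18,19-dihydroxylabda-8(17),13E-dien-15-oate | C=C1CC[C@H]2C(CO)(CO)CCC[C@]2(C)[C@H]1CC/C(C)=C/C(=O)OC(C)(C)C | intermediate
26 | tert-butyl 18-acetoxy-19-hydroxylabda-8(17),13E-dien-15-oate | C=C1CC[C@H]2[C@](CO)(COC(C)=O)CCC[C@]2(C)[C@H]1CC/C(C)=C/C(=O)OC(C)(C)C | intermediate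
27 | tert-butyl 18-acetoxy-19-[(phenoxycarbonothioyl)oxy]labda-8(17),13E-dien-15-oate | C=C1CC[C@H]2[C@](COC(=S)Oc3ccccc3)(COC(C)=O)CCC[C@]2(C)[C@H]1CC/C(C)=C/C(=O)OC(C)(C)C | intermediate
28 | tert-butyl 18-acetoxylabda-8(17),13E-dien-15-oate | C=C1CC[C@H]2[C@](C)(COC(C)=O)CCC[C@]2(C)[C@H]1CC/C(C)=C/C(=O)OC(C)(C)C | intermediate
29 | trimethylsilyl 18-acetoxylabda-8(17),13E-dien-15-oate | C=C1CC[C@H]2[C@](C)(COC(C)=O)CCC[C@]2(C)[C@H]1CC/C(C)=C/C(=O)O[Si](C)(C)C | intermediate (not isolated)
30 | 18-acetoxylabda-8(17),13E-dien-15-oic acid, (2E)-5-[(1S,4aR,5R,8aR)-5-(acetoxymethyl)-5,8a-dimethyl-2-methylidenedecahydronaphthalen-1-yl]-3-methylpent-2-enoic acid | C=C1CC[C@H]2[C@](C)(COC(C)=O)CCC[C@]2(C)[C@H]1CC/C(C)=C/C(=O)O | target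

**Count**

Total: 21 steps. Longest linear sequence: 20 steps (steps 1–11 and 13–21); step 12 is a one-step branch.

**Steps most likely to fail**

1. Step 9. The cationic boron catalyst may protodesilylate the silyl dienol ether or trigger Mukaiyama-type oligomerisation. The β,β-disubstituted enal may cyclise too slowly. The developing 1,3-diaxial contact between the axial C4 arm and the C10 methyl may erode trans or facial selectivity.
Fallback (auxiliary-controlled cycloaddition; sets out from 11, returns at 15): iodine–lithium exchange on 11 (t-BuLi, Et2O, −78 °C) and quenching with CO2 should give (2E)-6-{5-[(1E,3E)-4-(tert-butyldimethylsilyloxy)buta-1,3-dien-1-yl]-2,2-dimethyl-1,3-dioxan-5-yl}-3-methylhex-2-enoic acid F1, kept as its triethylammonium salt. Pivaloyl chloride/Et3N converts it into the mixed pivalic anhydride F2, which acylates lithiated (S)-4-benzyloxazolidin-2-one to give the N-enoyl imide F3. With Me2AlCl (1.4 equiv, CH2Cl2, −30 °C) the chelated s-cis imide should cyclise through the same endo transition state, with the benzyl group shielding the face opposite to the one required, to give the cycloadduct imide F4. LiBH4 (THF/MeOH, 0 °C) releases the auxiliary and gives the primary alcohol F5, and Dess–Martin oxidation returns aldehyde 15.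

2. Step 18. Site selectivity between two neopentyl primary hydroxyls may be poor, and the acetyl group may migrate between the two oxygen atoms during step 19.
Fallback (silyl differentiation with acylation last; sets out from 25, returns at 28): the bulkier t-BuPh2SiCl/imidazole (DMF, −20 °C) should silylate the equatorial arm to give tert-butyl 18-(tert-butyldiphenylsilyloxy)-19-hydroxylabda-8(17),13E-dien-15-oate F6. With no acyl group present, NaH/CS2/iodomethane gives the S-methyl xanthate F7 without migration risk. Bu3SnH/AIBN (toluene, 110 °C) gives the 19-deoxy silyl ether F8. Bu4NF frees tert-butyl 18-hydroxylabda-8(17),13E-dien-15-oate F9, and Ac2O/pyridine/DMAP gives 28.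

3. Step 11. The ylide may act as a base, causing β-elimination of silanol across C8–C9 (the 9α-H and the 8β-silyloxy group are anti-periplanar), or may simply enolise the hindered aldehyde.
Fallback (stabilised-phosphonate route; sets out from 15, returns at 21): dimethyl (2-oxopropyl)phosphonate with Ba(OH)2 (THF/H2O, rt) should olefinate the aldehyde under weakly basic conditions to give the (11E)-enone, 8β-(tert-butyldimethylsilyloxy)-18,19-(isopropylidenedioxy)-14,15,17-trinorlabda-6,11-dien-13-one F10. Hydrogenation (H2, Pd on carbon, EtOAc) saturates both alkenes to give the methyl ketone F11. Horner–Wadsworth–Emmons reaction with tert-butyl diethylphosphonoacetate/NaH (THF) gives 21 after chromatographic removal of the minor 13Z isomer. This route gives up the stereospecific coupling of step 13.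

**Further compounds**

F1 | step 9 | (2E)-6-{5-[(1E,3E)-4-(tert-butyldimethylsilyloxy)buta-1,3-dien-1-yl]-2,2-dimethyl-1,3-dioxan-5-yl}-3-methylhex-2-enoic acid | OC(=O)/C=C(\C)CCCC1(/C=C/C=C/O[Si](C)(C)C(C)(C)C)COC(C)(C)OC1
F2 | step 9 | mixed anhydride of F1 with pivalic acid | CC(C)(C)C(=O)OC(=O)/C=C(\C)CCCC1(/C=C/C=C/O[Si](C)(C)C(C)(C)C)COC(C)(C)OC1
F3 | step 9 | (4S)-4-benzyl-3-[(2E)-6-{5-[(1E,3E)-4-(tert-butyldimethylsilyloxy)buta-1,3-dien-1-yl]-2,2-dimethyl-1,3-dioxan-5-yl}-3-methylhex-2-enoyl]oxazolidin-2-one | O=C(/C=C(\C)CCCC1(/C=C/C=C/O[Si](C)(C)C(C)(C)C)COC(C)(C)OC1)N1[C@@H](Cc2ccccc2)COC1=O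
F4 | step 9 | N-acyl oxazolidinone cycloadduct (8β-silyloxy, 9β-acyl, 10β-methyl, 5α-H, Δ6) | [C@H]1(O[Si](C)(C)C(C)(C)C)C=C[C@H]2C3(COC(C)(C)OC3)CCC[C@]2(C)[C@H]1C(=O)N1[C@@H](Cc2ccccc2)COC1=O
F5 | step 9 | 8β-(tert-butyldimethylsilyloxy)-18,19-(isopropylidenedioxy)-12,13,14,15,16,17-hexanorlabd-6-en-11-ol | [C@H]1(O[Si](C)(C)C(C)(C)C)C=C[C@H]2C3(COC(C)(C)OC3)CCC[C@]2(C)[C@H]1CO
F6 | step 18 | tert-butyl 18-(tert-butyldiphenylsilyloxy)-19-hydroxylabda-8(17),13E-dien-15-oate | C=C1CC[C@H]2[C@](CO)(CO[Si](c3ccccc3)(c3ccccc3)C(C)(C)C)CCC[C@]2(C)[C@H]1CC/C(C)=C/C(=O)OC(C)(C)C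
F7 | step 18 | tert-butyl 18-(tert-butyldiphenylsilyloxy)-19-{[(methylsulfanyl)carbonothioyl]oxy}labda-8(17),13E-dien-15-oate | C=C1CC[C@H]2[C@](COC(=S)SC)(CO[Si](c3ccccc3)(c3ccccc3)C(C)(C)C)CCC[C@]2(C)[C@H]1CC/C(C)=C/C(=O)OC(C)(C)C
F8 | step 18 | tert-butyl 18-(tert-butyldiphenylsilyloxy)labda-8(17),13E-dien-15-oate | C=C1CC[C@H]2[C@](C)(CO[Si](c3ccccc3)(c3ccccc3)C(C)(C)C)CCC[C@]2(C)[C@H]1CC/C(C)=C/C(=O)OC(C)(C)C
F9 | step 18 | tert-butyl 18-hydroxylabda-8(17),13E-dien-15-oate | C=C1CC[C@H]2[C@](C)(CO)CCC[C@]2(C)[C@H]1CC/C(C)=C/C(=O)OC(C)(C)C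
F10 | step 11 | (11E)-8β-(tert-butyldimethylsilyloxy)-18,19-(isopropylidenedioxy)-14,15,17-trinorlabda-6,11-dien-13-one | [C@H]1(O[Si](C)(C)C(C)(C)C)C=C[C@H]2C3(COC(C)(C)OC3)CCC[C@]2(C)[C@H]1/C=C/C(C)=O
F11 | step 11 | 8β-(tert-butyldimethylsilyloxy)-18,19-(isopropylidenedioxy)-14,15,17-trinorlabdan-13-one | [C@H]1(O[Si](C)(C)C(C)(C)C)CC[C@H]2C3(COC(C)(C)OC3)CCC[C@]2(C)[C@H]1CCC(C)=O
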